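The readings were computed for an exercise, and the scatter is random.

A flat target curve tempts one to call the winter flask finished and to count nothing beyond what the two readings show.

| flask | starting material | second substrate | free catalyst | temperature | remark | time |
|---|---|---|---|---|---|---|
| winter | 0.94 M | 0.94 M | 2.5 mM | −20 °C | the very flask that is asked about, followed so far |  |
| autumn | 0.94 M | 0.94 M | 2.5 mM | −25 °C | run made earlier |  |
| flask | 0.94 M | 0.940 M | 2.5 mM | −20 °C |  | 8.0 d |

- winter (time / h: target / %, starting material / %): 6.00: 14.8, 78.7; 20.0: 30.4, 40.3; 30.0: 35.6, 24.9; 50.0: 39.9, 10.0; 72.0: 40.8, 6.5; 96.0: 40.6, 5.4; 120: 40.9, 5.3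
- autumn (time / h: target / %, starting material / %): 6.00: 8.9, 89.5; 20.0: 19.3, 68.1; 30.0: 23.1, 55.2; 50.0: 27.8, 37.2; 72.0: 29.5, 25.5; 96.0: 30.1, 18.7; 120: 30.7, 15.8

(each reading ± 0.3 percentage points)

- Thursday's: at 8.0 d raise the temperature by 20 K, then wait 8.0 d
- Friday's: at 8.0 d take out 90% of the target then present, then wait 8.0 d
- Monday's: change nothing and wait 8.0 d more
- Wednesday's: at 8.0 d add free catalyst, 100% of the amount charged, then wait 8.0 d

- target that was removed still counts
- additions bring no volume worth counting

- target, in percent of the starting material first charged, at 8.0 d
- which option adds most target ("none" when 2 percentage points or less is all one gets) (Thursday's / Friday's / Monday's / Wednesday's / none)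
- target present, with what was taken out counted in, in percent of the starting material first charged, after Thursday's
- target present, with what was taken out counted in, in percent of the starting material first charged, after Friday's

1. The bench rule says that once target stands still, the ceiling is target plus free starting material. In the winter run at 120 h this is 46.2%, so the rule allows Thursday's and Friday's no more than the 5.3% of starting material still free.

2. The rule stops working when the unread gap rivals the target. Here the gap is 53.8%, more than the target. The catalyst charge, 0.266% of the starting material, is far less than this gap. The winter run reads 1.32 for the split ratio S, the unread gap divided by target at the last reading.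

3. The autumn run, its starting material still falling at the last reading, ends with a gap of 53.5% and a ratio of 1.74. My reading is thermodynamic control: target stands in equilibrium with an unread partner.

4. In logarithms, lg S is 0.119 in the winter run and 0.241 in the autumn run, a fall of 0.122 for 5.00 K of warming. Thursday's rise is 4.00 such steps, so, assuming the fall stays even per kelvin, lg S becomes −0.370 and S becomes 0.427.

5. I take target at 8.0 d as 40.9% and assume the free starting material stays put. The pool of target and partner is then 94.7%. Thursday's gives 66.4% of target. Friday's takes out 36.8%, the rest splits again at S, and the total is 61.8%. Wednesday's can draw on 5.3% of free starting material. My choice is Thursday's, ahead of Friday's.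

The forecast gives 40.8%, Wednesday's, 41% and 40.8%, holding that “Warming a dead system or removing target should therefore change little”.

The flask gives 41.2%, with Thursday's best, 68.4% after Thursday's and 62.1% after Friday's.

    catalyst intermediate B → free catalyst + second product (k = 0.00920 s⁻¹, Ea = 76.0 kJ mol⁻¹)
    catalyst intermediate B + target → spent catalyst (k = 1.10 × 10⁻⁴ M⁻¹ s⁻¹, Ea = 47.0 kJ mol⁻¹)
    second substrate + free catalyst ⇌ catalyst intermediate B (K = 51.0 M⁻¹, k = 0.460 M⁻¹ s⁻¹, Ea = 48.0 kJ mol⁻¹, ΔH = −75.0 kJ mol⁻¹)
    catalyst intermediate A → free catalyst + target (k = 0.00560 s⁻¹, Ea = 66.0 kJ mol⁻¹)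
    starting material + free catalyst ⇌ catalyst intermediate A (K = 110 M⁻¹, k = 0.620 M⁻¹ s⁻¹, Ea = 42.0 kJ mol⁻¹, ΔH = −12.0 kJ mol⁻¹)
    target ⇌ isomer of the product (K = 1.30, k = 4.40 × 10⁻⁵ s⁻¹, Ea = 82.0 kJ mol⁻¹, ΔH = −35.0 kJ mol⁻¹)
    (constants at −20 °C)

The gap is the isomer of the product, 53.5% at 192 h, and its relaxation half-life with target by that step alone, 2.47 h, is short against the time. Shared out at S, the 5.06% of starting material still free reckons at 2.2 percentage points of target, and Wednesday's adds 2.2 points.

A neighbour flask with c(second substrate) = 2.3 M ends with 34.4% of its starting material free, so S at the same temperature gives 28.3% of target. The computed value for that neighbour flask is 28.4%.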